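- 5.23 min: that is how long I read a molecule of X as lasting at 70 °C, from G's fall in Sunday's run by 3.00 min set against its stall by 25.0 min.
- At that stall the G gone equals, mole for mole, 23.8 % of the X charged, so I read a second road at X's fork: G on one side, a clock on cX on the other.

all flasks: J 0.125 M

|  | G | X | temperature | remark | time |
|---|---|---|---|---|---|
| Sunday's | 0.25 M | 0.325 M | 70 °C | run made earlier |  |
| Monday's | 0.25 M | 0.16 M | 70 °C | run made earlier |  |
| eta | 0.25 M (fed, over 25 min) | 0.325 M | 70 °C | all else is in the flask from the start; the feed brings no volume worth counting | 40 min |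
| gamma | 0.25 M | 0.325 M (fed, over 25 min) | 70 °C | all else is in the flask from the start; the feed brings no volume worth counting | 40 min |
| theta | 0.25 M (fed, over 25 min) | 0.325 M |  | the addition at 30 °C, then warmed to 70 °C; the feed brings no volume worth counting | 40 min |
| delta | 0.25 M | 0.325 M (fed, over 6.0 min) | 70 °C | all else is in the flask from the start; the feed brings no volume worth counting | 40 min |

| run | time / min | Z / % | G / % |
|---|---|---|---|
| Sunday's | 3.00 | 12.7 | 85.1 |
| Sunday's | 8.00 | 18.5 | 74.6 |
| Sunday's | 15.0 | 16.5 | 70.0 |
| Sunday's | 25.0 | 11.3 | 69.1 |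
| Monday's | 0.667 | 2.6 | 97.5 |
| Monday's | 1.33 | 4.2 | 95.7 |
| Monday's | 3.00 | 6.9 | 92.2 |
| Monday's | 8.00 | 10.1 | 86.8 |

(each reading ± 0.3 percentage points)

- the numbers in the tables scatter with a standard deviation of 0.3 percentage points
- the earlier runs do not show what temperature does; that part of a forecast is a guess

- the flask with the highest amount of Z, in percent of the G charged ("all alike" if they lie within 1.5 percentage points) (eta / gamma / theta / delta / all alike)
- final Z, as a percentage of the G charged, in eta
- final Z, as a percentage of the G charged, in gamma
- final Z, as a percentage of the G charged, in theta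
- final Z, as a percentage of the G charged, in delta

- Next rung up the ladder: the quick feed of 6.0 min in delta runs a little longer than X's life, so in delta I expect X to pile up while the feed runs.
- Next comes Z's life, which I read as 26.4 min from Sunday's late pseudo-first-order fall of Z, and the slow feed of 25 min is still shorter than that life.
- The top rung is the 40 min window, and it is longer than Z's life, so what counts at the end is how long ago Z was made.
- I therefore carry the age of the charge, the time from the mean moment X and G stand together at 70 °C to the end of the flask, and I read Z off Sunday's curve at that age.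
- In gamma, X arrives on average halfway through the feed, so the age is 27.5 min, and extending Sunday's fall gives me 10.3 %.
- In delta the age is 37.0 min, which gives me 7.17 %.
- Eta differs, since after one life of X its G has come in to 20.9 % of the charge; scaling Sunday's uptake by that gives 7.73 % made, and at an age of 29.5 min I expect 2.53 %.
- In theta I guess that 30 °C holds the flask still, so the age is 15.0 min and Sunday's reading there gives 16.5 %, my highest.
- The forecast, “assuming the clock starts at t = 0”, names theta, with eta 2.1 %, gamma 2 %, theta 13 % and delta 4.2 %, and so parts from my reckoning in gamma and delta, while in theta it starts from the same Sunday reading as I do and shades it down as a guess.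
- The flasks give theta as highest, with eta 2.87 %, gamma 10.4 %, theta 17.2 % and delta 6.86 %.

    G + Z → L (k = 0.00233 L mol⁻¹ s⁻¹, Ea = 68.0 kJ mol⁻¹)
    G + X ⇌ J + Z (K = 1.20, k = 0.00367 L mol⁻¹ s⁻¹, Ea = 60.0 kJ mol⁻¹, ΔH = −32.0 kJ mol⁻¹)
    Z + X ⇌ J + D (K = 0.150, k = 0.00160 L mol⁻¹ s⁻¹, Ea = 67.0 kJ mol⁻¹, ΔH = −4.00 kJ mol⁻¹)
    X → E (k = 0.00235 s⁻¹, Ea = 110 kJ mol⁻¹)
    D + X ⇌ J + Q (K = 0.130, k = 0.0103 L mol⁻¹ s⁻¹, Ea = 73.0 kJ mol⁻¹, ΔH = 20.0 kJ mol⁻¹)
    (constants at 70 °C)

- Gamma ends at 10.4 % against my 10.3 % at an age of 27.5 min, and delta, the second flask, ends at 6.86 % against my 7.17 % at an age of 37.0 min. The largest single effect I can prove on theta's lead over eta is the loss of X to E . At 25.0 min, theta holds 93.8 % of its X and eta 2.20 %. Without that loss, the gap of 14 percentage points between the two shrinks to 0.67 points.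

The readings come from a simulation for an exercise; scatter was added.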